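**Plan**
- Retrosynthetic cuts, in order: the three O–Si bonds and the C4 ketone/carbinol level; then C1''–C2'' (benzylic CH2 on C5' of ring B to the vinylic CH) together with C3''–CH3; then C3–C1' (ring C to ring B).
- Forward: rings A/C are bought as 7-hydroxychromone and ring B as 5-bromo-2,4-dihydroxybenzaldehyde, so no ring is built. C3–C1' comes from C3–H zincation/Negishi coupling, the formyl carbon is taken to CH2Cl, and the C10 chain is then completed and attached in one flask.
- Enabling feature: C1'' sits on C5' of ring B, ortho to O4' and para to O2'. It can therefore be bought as the formyl carbon of a resorcylaldehyde at exactly this position, and its chloride is a highly activated benzylic electrophile. The C2''=C3'' alkene carries CH3 cis to C1'', which is the imprint of a syn CH3–metal addition to a terminal alkyne.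
- Key event: three-component syn-methyl-benzylation of a C8 enyne (Zr-catalysed methylalumination, then Ni(0)-catalysed alkenyl–benzyl coupling). It makes two C–C bonds, sets the E geometry and completes the carbon skeleton in one operation, and it avoids the O/C, C3'/C5' and ring-A selectivity problems of a direct geranylation.
- Stereochemistry: the core stays a flat isoflavone until the organometallic work is finished. C3 is then set by dynamic kinetic resolution in an asymmetric transfer-hydrogenation cascade (cis-(3R,4R)-isoflavan-4-ol). The helper C4 carbinol is oxidised back without base, and the silyl groups leave under weakly acidic fluoride, so 3R is kept.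

Key step: step 7

Remark: the C3 centre of the given SMILES is R. Isoflavonoid numbering is used (O1–C8a for rings C/A, C1'–C6' for ring B, C1''–C8'' for the chain). TBS = tert-butyldimethylsilyl.

**Route**

Step 1
Reactants: 1 7-hydroxy-4H-chromen-4-one
Product: 2 7-(tert-butyldimethylsilyloxy)-4H-chromen-4-one
Conditions: TBSCl, imidazole, DMF, rt
Reagents that add atoms: tert-butyldimethylsilyl chloride CC(C)(C)[Si](C)(C)Cl
Why: Imidazole-promoted O-silylation of the only acidic OH; the aryl silyl ether should tolerate the neutral organozinc, organoaluminium and transfer-hydrogenation steps and can be removed at the end without base or strong acid.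

Step 2
Reactants: 3 5-bromo-2,4-dihydroxybenzaldehyde
Product: 4 5-bromo-2,4-bis(tert-butyldimethylsilyloxy)benzaldehyde
Conditions: TBSCl (2.5 equiv), imidazole, DMF, rt
Reagents that add atoms: tert-butyldimethylsilyl chloride CC(C)(C)[Si](C)(C)Cl
Why: Exhaustive O-silylation (excess reagent because the chelated ortho-OH reacts more slowly) masks the future O2' and O4', while the bromide (future C1') and the formyl carbon (future C1'') stay available.

Step 3
Reactants: 2 7-(tert-butyldimethylsilyloxy)-4H-chromen-4-one; 4 5-bromo-2,4-bis(tert-butyldimethylsilyloxy)benzaldehyde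
Product: 6 7,2',4'-tris(tert-butyldimethylsilyloxy)-5'-formylisoflavone, via C3-zincated chromone 5 (not isolated)
Conditions: TMPZnCl·LiCl (1.2 equiv), THF, 0 °C to rt; then 4, Pd(OAc)2 (2 mol %), SPhos (4 mol %), 50 °C
Reagents that add atoms: none
Why: Carbonyl-directed C3–H zincation of the chromone by the magnesium-free TMP zinc amide followed by Negishi cross-coupling is a known entry to isoflavones, and the neutral organozinc should spare both the formyl group and the base-labile aryl silyl ethers.

Step 4
Reactants: 6 7,2',4'-tris(tert-butyldimethylsilyloxy)-5'-formylisoflavone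
Product: 7 7,2',4'-tris(tert-butyldimethylsilyloxy)-5'-(hydroxymethyl)isoflavone
Conditions: NaBH4, THF/MeOH, −40 °C; AcOH quench
Reagents that add atoms: none
Why: Chemoselective borohydride reduction, since the aldehyde is far more electrophilic than the vinylogous-ester carbonyl of the isoflavone; low temperature and instant protonation of the alkoxide by methanol should suppress 1,4-reduction and O-to-O silyl migration.

Step 5
Reactants: 7 7,2',4'-tris(tert-butyldimethylsilyloxy)-5'-(hydroxymethyl)isoflavone
Product: 9 7,2',4'-tris(tert-butyldimethylsilyloxy)-5'-(chloromethyl)isoflavone, via benzylic mesylate 8 (not isolated)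
Conditions: MsCl, Et3N, THF, −10 °C; then LiCl, 0 °C to rt; used crude
Reagents that add atoms: lithium chloride [Li+].[Cl-]
Why: Mesylation with in situ chloride displacement is standard for electron-rich benzylic alcohols; the O2'/O4' donors make the mesylate very labile, so the displacement should be fast, and the chloride is carried on without chromatography.

Step 6
Reactants: 10 5-bromo-2-methylpent-2-ene
Product: 11 6-methylhept-5-en-1-yne
Conditions: HC≡CLi·H2NCH2CH2NH2, DMSO, 0 °C to rt
Reagents that add atoms: lithium acetylide ethylenediamine complex [Li]C#C.NCCN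
Why: SN2 alkylation of lithium acetylide with a primary homoallylic bromide in a dipolar aprotic solvent is a standard terminal-alkyne synthesis.

Step 7
Reactants: 11 6-methylhept-5-en-1-yne; 9 7,2',4'-tris(tert-butyldimethylsilyloxy)-5'-(chloromethyl)isoflavone
Product: 13 7,2',4'-tris(tert-butyldimethylsilyloxy)-5'-[(2E)-3,7-dimethylocta-2,6-dien-1-yl]isoflavone, via (E)-alkenyldimethylalane 12 (not isolated)
Conditions: 11, Me3Al (1.5 equiv), Cp2ZrCl2 (10 mol %), ClCH2CH2Cl, 0 °C to rt; excess Me3Al and solvent removed in vacuo; THF; then 9, NiCl2(PPh3)2/n-BuLi (1:2, 3 mol %), −20 °C to rt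
Reagents that add atoms: trimethylaluminium C[Al](C)C
Why: Zirconium-catalysed syn-methylalumination (Negishi carboalumination) of the terminal alkyne puts CH3 on C3'' and aluminium on the terminal carbon C2'' from the same face, so alane 12 already holds the E geometry (CH3 cis to the metal) while the remote trisubstituted C6''=C7'' alkene is left alone. Ni(0) then inserts into the C1''–Cl bond of 9, which is strongly activated because C1'' hangs on C5' of ring B ortho to O4' and para to O2'; transmetalation moves the sp2 alkenyl group from aluminium in preference to methyl, and reductive elimination forms C1''–C2'' with retention of the alkene geometry. The closest known reaction type is the Ni(0)- or Pd(0)-catalysed coupling of (E)-2-methylalk-1-enylalanes with polyalkoxybenzyl chlorides and chloromethylquinones, as used for prenylated quinones. No ring is closed and no stereocentre is made; the one stereo-element set is the E-C2''=C3'' double bond, controlled by the syn addition and the stereoretentive coupling. The step needs site selectivity on ring B, which is secured because C1'' is the former formyl carbon of 3 (no C- versus O-, C3' versus C5' or ring-A alkylation and no allylic transposition can occur), and it needs chemoselectivity over the chromone, which is a vinylogous ester locked s-trans (no six-membered delivery from carbonyl-bound aluminium to C2) and is further shielded by removal of excess Me3Al, by THF as Lewis-basic solvent and by the low temperature. The core is still a flat isoflavone at this stage, so no epimerisable centre is exposed to the organometallic reagents.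

Step 8
Reactants: 13 7,2',4'-tris(tert-butyldimethylsilyloxy)-5'-[(2E)-3,7-dimethylocta-2,6-dien-1-yl]isoflavone
Product: 15 (3R,4R)-cis-7,2',4'-tris(tert-butyldimethylsilyloxy)-5'-geranylisoflavan-4-ol, via racemising isoflavanone 14 (not isolated)
Conditions: RuCl[(R,R)-TsDPEN](p-cymene) (3 mol %), HCO2H/Et3N, EtOAc, 40 °C
Reagents that add atoms: none
Why: Noyori–Ikariya asymmetric transfer-hydrogenation cascade with dynamic kinetic resolution, a reaction type known for isoflavones and isoflavanones: Ru–H first reduces C2=C3 in a 1,4 sense to 14, whose C3–H (alpha to C4=O and benzylic) epimerises quickly in the amine-containing medium, and the (R,R)-catalyst (4R by the aryl ketone model) should reduce only the 3R ketone fast, with hydride delivered to C4 anti to ring B, which gives the cis-(3R,4R) alcohol and leaves the isolated trisubstituted alkenes untouched.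

Step 9
Reactants: 15 (3R,4R)-cis-7,2',4'-tris(tert-butyldimethylsilyloxy)-5'-geranylisoflavan-4-ol
Product: 16 (3R)-7,2',4'-tris(tert-butyldimethylsilyloxy)-5'-geranylisoflavanone
Conditions: Dess–Martin periodinane, CH2Cl2, 0 °C to rt
Reagents that add atoms: none
Why: Dess–Martin oxidation under base-free conditions removes the helper C4 stereocentre without enolising the new ketone, so the 3R configuration should be retained, as in the known transfer-hydrogenation/re-oxidation route to isoflavanones.

Step 10
Reactants: 16 (3R)-7,2',4'-tris(tert-butyldimethylsilyloxy)-5'-geranylisoflavanone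
Product: 17 (3R)-7,2',4'-trihydroxy-5'-geranylisoflavanone (target)
Conditions: Et3N·3HF (excess), THF, 0 °C to rt; pH 6 buffer work-up
Reagents that add atoms: none
Why: Fluoride cleavage of the three aryl silyl ethers in a weakly acidic medium; the absence of free base should avoid C3 epimerisation, and the absence of strong acid should avoid chroman formation between O4'–H and C2''=C3'' and dehydrative closure of O2'–H onto C4.

**Compound list**
1 | 7-hydroxy-4H-chromen-4-one | O=c1ccoc2cc(O)ccc12 | starting material
2 | 7-(tert-butyldimethylsilyloxy)-4H-chromen-4-one | O=c1ccoc2cc(O[Si](C)(C)C(C)(C)C)ccc12 | intermediate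
3 | 5-bromo-2,4-dihydroxybenzaldehyde | O=Cc1cc(Br)c(O)cc1O | starting material
4 | 5-bromo-2,4-bis(tert-butyldimethylsilyloxy)benzaldehyde | O=Cc1cc(Br)c(O[Si](C)(C)C(C)(C)C)cc1O[Si](C)(C)C(C)(C)C | intermediate
5 | [7-(tert-butyldimethylsilyloxy)-4-oxo-4H-chromen-3-yl]zinc chloride (LiCl complex, not isolated) | O=c1c([Zn]Cl)coc2cc(O[Si](C)(C)C(C)(C)C)ccc12 | intermediate
6 | 7,2',4'-tris(tert-butyldimethylsilyloxy)-5'-formylisoflavone | O=Cc1cc(-c2coc3cc(O[Si](C)(C)C(C)(C)C)ccc3c2=O)c(O[Si](C)(C)C(C)(C)C)cc1O[Si](C)(C)C(C)(C)C | intermediate
7 | 7,2',4'-tris(tert-butyldimethylsilyloxy)-5'-(hydroxymethyl)isoflavone | OCc1cc(-c2coc3cc(O[Si](C)(C)C(C)(C)C)ccc3c2=O)c(O[Si](C)(C)C(C)(C)C)cc1O[Si](C)(C)C(C)(C)C | intermediate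
8 | 7,2',4'-tris(tert-butyldimethylsilyloxy)-5'-(methanesulfonyloxymethyl)isoflavone (not isolated) | CS(=O)(=O)OCc1cc(-c2coc3cc(O[Si](C)(C)C(C)(C)C)ccc3c2=O)c(O[Si](C)(C)C(C)(C)C)cc1O[Si](C)(C)C(C)(C)C | intermediate
9 | 7,2',4'-tris(tert-butyldimethylsilyloxy)-5'-(chloromethyl)isoflavone | ClCc1cc(-c2coc3cc(O[Si](C)(C)C(C)(C)C)ccc3c2=O)c(O[Si](C)(C)C(C)(C)C)cc1O[Si](C)(C)C(C)(C)C | intermediate
10 | 5-bromo-2-methylpent-2-ene | CC(C)=CCCBr | starting material
11 | 6-methylhept-5-en-1-yne | CC(C)=CCCC#C | intermediate
12 | [(1E)-2,6-dimethylhepta-1,5-dien-1-yl]dimethylalane (not isolated) | CC(C)=CCC/C(C)=C/[Al](C)C | intermediate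
13 | 7,2',4'-tris(tert-butyldimethylsilyloxy)-5'-[(2E)-3,7-dimethylocta-2,6-dien-1-yl]isoflavone | CC(C)=CCC/C(C)=C/Cc1cc(-c2coc3cc(O[Si](C)(C)C(C)(C)C)ccc3c2=O)c(O[Si](C)(C)C(C)(C)C)cc1O[Si](C)(C)C(C)(C)C | intermediate
14 | 7,2',4'-tris(tert-butyldimethylsilyloxy)-5'-geranylisoflavanone, both C3 epimers in equilibrium (not isolated) | CC(C)=CCC/C(C)=C/Cc1cc(C2COc3cc(O[Si](C)(C)C(C)(C)C)ccc3C2=O)c(O[Si](C)(C)C(C)(C)C)cc1O[Si](C)(C)C(C)(C)C | intermediate
15 | (3R,4R)-cis-7,2',4'-tris(tert-butyldimethylsilyloxy)-5'-geranylisoflavan-4-ol | CC(C)=CCC/C(C)=C/Cc1cc([C@@H]2COc3cc(O[Si](C)(C)C(C)(C)C)ccc3[C@@H]2O)c(O[Si](C)(C)C(C)(C)C)cc1O[Si](C)(C)C(C)(C)C | intermediate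
16 | (3R)-7,2',4'-tris(tert-butyldimethylsilyloxy)-5'-geranylisoflavanone | CC(C)=CCC/C(C)=C/Cc1cc([C@@H]2COc3cc(O[Si](C)(C)C(C)(C)C)ccc3C2=O)c(O[Si](C)(C)C(C)(C)C)cc1O[Si](C)(C)C(C)(C)C | intermediate
17 | (3R)-3-{5-[(2E)-3,7-dimethylocta-2,6-dien-1-yl]-2,4-dihydroxyphenyl}-7-hydroxy-2,3-dihydro-4H-chromen-4-one | CC(C)=CCC/C(C)=C/Cc1cc([C@@H]2COc3cc(O)ccc3C2=O)c(O)cc1O | target

**Step count**
Total step count: 10.
Longest linear sequence: 8 (steps 2, 3, 4, 5, 7, 8, 9, 10, from 3).

**Steps most likely to fail**

1. Step 7.
   - Risk: aluminium-bound methyl or alkenyl groups may add to the chromone (1,2 at C4, or nickel-promoted 1,4 at C2). The very electron-rich benzylic chloride may also ionise under Lewis acid and self-condense or homocouple before it is coupled.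
   - Fallback (polarity reversal, no aluminium near the chromone): it sets out from 11 and 9 and comes back at 13. Alane 12 is generated as before and quenched with iodine to give (E)-1-iodo-2,6-dimethylhepta-1,5-diene F1. Chloride 9 is treated with zinc dust and LiCl in THF to give the benzylic zinc chloride F2. A Pd(0)-catalysed Negishi coupling of F2 with F1, which retains the alkene geometry, forms the same C1''–C2'' bond and gives 13.

2. Step 3.
   - Risk: metalation may drift from C3 to the more acidic C2. Oxidative addition into the hindered, electron-rich bromide may be slow enough for the zinc species to decay or to attack the formyl group.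
   - Fallback (halogen-defined C3 and a boron nucleophile): it sets out from 4 and comes back at 6. Rings A/C are then taken from commercial 2,4-dihydroxyacetophenone instead of 1 and 2. Selective silylation of the non-chelated 4-OH gives 1-[4-(tert-butyldimethylsilyloxy)-2-hydroxyphenyl]ethanone F3. Condensation with DMF dimethyl acetal gives the enaminone F4. Iodine-induced cyclisation gives 7-(tert-butyldimethylsilyloxy)-3-iodo-4H-chromen-4-one F5. Miyaura borylation of 4 gives the pinacol boronate F6. Suzuki–Miyaura coupling of F5 with F6 under nearly anhydrous phosphate conditions (to spare the aryl silyl ethers) gives 6.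

3. Step 8.
   - Risk: the 1,4-reduction of the hindered 2'-silyloxy isoflavone may be sluggish, or C3 epimerisation may not keep pace with ketone reduction, which would erode facial and diastereoselectivity.
   - Fallback (stereoablative protonation instead of reduction/re-oxidation): it sets out from 13 and comes back at 16, by-passing 15 and step 9. 1,4-Reduction of 13 with L-Selectride (THF, −78 °C) and trapping of the enolate with allyl chloroformate should give the allyl enol carbonate F7. Pd(0) with a chiral t-Bu-PHOX-type ligand and Meldrum's acid as proton source should then give 16 directly. This decarboxylative asymmetric protonation is a reaction type known for isoflavanones, and the ligand enantiomer is chosen for 3R.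

**Further compounds**
F1 | step 7 | (E)-1-iodo-2,6-dimethylhepta-1,5-diene | CC(C)=CCC/C(C)=C/I
F2 | step 7 | {2,4-bis(tert-butyldimethylsilyloxy)-5-[7-(tert-butyldimethylsilyloxy)-4-oxo-4H-chromen-3-yl]benzyl}zinc chloride | Cl[Zn]Cc1cc(-c2coc3cc(O[Si](C)(C)C(C)(C)C)ccc3c2=O)c(O[Si](C)(C)C(C)(C)C)cc1O[Si](C)(C)C(C)(C)C
F3 | step 3 | 1-[4-(tert-butyldimethylsilyloxy)-2-hydroxyphenyl]ethanone | CC(=O)c1ccc(O[Si](C)(C)C(C)(C)C)cc1O
F4 | step 3 | (E)-1-[4-(tert-butyldimethylsilyloxy)-2-hydroxyphenyl]-3-(dimethylamino)prop-2-en-1-one | CN(C)/C=C/C(=O)c1ccc(O[Si](C)(C)C(C)(C)C)cc1O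
F5 | step 3 | 7-(tert-butyldimethylsilyloxy)-3-iodo-4H-chromen-4-one | O=c1c(I)coc2cc(O[Si](C)(C)C(C)(C)C)ccc12
F6 | step 3 | 2,4-bis(tert-butyldimethylsilyloxy)-5-(4,4,5,5-tetramethyl-1,3,2-dioxaborolan-2-yl)benzaldehyde | O=Cc1cc(B2OC(C)(C)C(C)(C)O2)c(O[Si](C)(C)C(C)(C)C)cc1O[Si](C)(C)C(C)(C)C
F7 | step 8 | allyl 7-(tert-butyldimethylsilyloxy)-3-[2,4-bis(tert-butyldimethylsilyloxy)-5-geranylphenyl]-2H-chromen-4-yl carbonate | CC(C)=CCC/C(C)=C/Cc1cc(C2=C(OC(=O)OCC=C)c3ccc(O[Si](C)(C)C(C)(C)C)cc3OC2)c(O[Si](C)(C)C(C)(C)C)cc1O[Si](C)(C)C(C)(C)C
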